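## Retrosynthetic overview

- The (E)-stilbene bond is cut by a Mizoroki–Heck disconnection into a 6-vinyl-1,4-benzodioxane and a protected 5-bromoresorcinol; the vinyl group comes from an aldehyde.
- The cis-2,3-diaryl-1,4-dioxane ring, the only ring made, is cut into a threo 1,2-diaryl-1,2-diol and 4-fluoro-3-hydroxybenzaldehyde. The phenol oxygen enters at the catechol-bearing carbon with inversion, and the other diol oxygen closes onto the C–F carbon with retention.
- The threo diol comes from L-tartrate acetonide by two successive iridium/nickel photoredox decarboxylative arylations; each aryl group enters trans to its neighbour on the dioxolane, so L-tartrate relays its configuration to both carbons.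
- Ring order: the dioxolane template and all arenes are bought; the benzodioxane ring is formed in step 8; the stilbene is made last.

Assumption: the SMILES is read as the cis-2,3-diaryl isomer, catechol-bearing carbon R and resorcinol-bearing carbon S ((2S,3R) in benzodioxine numbering), and every compound marked starting material is taken as a catalogue item.

## Route

Step 1
Reactants: 1 4-bromobenzene-1,2-diol
Product: 2 4-bromo-1,2-bis(triisopropylsilyloxy)benzene
Conditions: iPr3SiOTf (2.3 equiv), 2,6-lutidine (3 equiv), CH2Cl2, 0 °C to rt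
Reagents that add atoms: triisopropylsilyl trifluoromethanesulfonate, CC(C)[Si](C(C)C)(C(C)C)OS(=O)(=O)C(F)(F)F
Why: Phenol silylation (silyl ether protection) with the silyl triflate, which is reactive enough to cap the hindered second catechol oxygen; no stereocentre is involved.

Step 2
Reactants: 3 5-bromobenzene-1,3-diol
Product: 4 1-bromo-3,5-bis(triisopropylsilyloxy)benzene
Conditions: iPr3SiCl (2.3 equiv), imidazole (4 equiv), DMF, rt
Reagents that add atoms: triisopropylsilyl chloride, CC(C)[Si](Cl)(C(C)C)C(C)C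
Why: Standard imidazole-promoted phenol silylation of two unhindered phenols; no stereocentre is involved.

Step 3
Reactants: 5 dimethyl (4R,5R)-2,2-dimethyl-1,3-dioxolane-4,5-dicarboxylate (dimethyl 2,3-O-isopropylidene-L-tartrate)
Product: 6 (4R,5R)-5-(methoxycarbonyl)-2,2-dimethyl-1,3-dioxolane-4-carboxylic acid
Conditions: KOH (1.0 equiv), MeOH, 0 °C to rt; then 1 M HCl to pH 3
Reagents that add atoms: potassium hydroxide, [K+].[OH-]
Why: Mono-saponification of the C2-symmetric diester stops at the carboxylate monoester because the anion resists a second hydroxide attack, and both tartrate centres stay (4R,5R).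

Step 4
Reactants: 6 (4R,5R)-5-(methoxycarbonyl)-2,2-dimethyl-1,3-dioxolane-4-carboxylic acid (1.5 equiv); 2 4-bromo-1,2-bis(triisopropylsilyloxy)benzene
Product: 7 methyl (4R,5S)-5-[3,4-bis(triisopropylsilyloxy)phenyl]-2,2-dimethyl-1,3-dioxolane-4-carboxylate (trans)
Conditions: Ir[dF(CF3)ppy]2(dtbbpy)PF6 (1 mol %), NiCl2·glyme (10 mol %), 4,4'-di-tert-butyl-2,2'-bipyridine (dtbbpy, 15 mol %), Cs2CO3, degassed DMF, 450 nm LEDs, 25 °C
Reagents that add atoms: none
Why: Iridium/nickel dual photoredox decarboxylative arylation, in which the photo-oxidised carboxylate loses CO2 to a dioxolan-4-yl radical that the aryl–nickel species captures and couples anti to the neighbouring ester, so the new benzylic centre (5S, trans) is set by the intact tartrate centre C4.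

Step 5
Reactants: 7 methyl (4R,5S)-5-[3,4-bis(triisopropylsilyloxy)phenyl]-2,2-dimethyl-1,3-dioxolane-4-carboxylate
Product: 8 (4R,5S)-5-[3,4-bis(triisopropylsilyloxy)phenyl]-2,2-dimethyl-1,3-dioxolane-4-carboxylic acid
Conditions: LiOH·H2O (2 equiv), THF/H2O 3:1, 0 °C; then cold 1 M HCl to pH 3
Reagents that add atoms: lithium hydroxide, [Li+].[OH-]
Why: Saponification of an activated α-alkoxy ester that the hindered aryl silyl ethers survive; epimerisation at C4 would not matter because that centre becomes a radical in step 6, and the benzylic centre C5 is not acidic.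

Step 6
Reactants: 8 (4R,5S)-5-[3,4-bis(triisopropylsilyloxy)phenyl]-2,2-dimethyl-1,3-dioxolane-4-carboxylic acid; 4 1-bromo-3,5-bis(triisopropylsilyloxy)benzene (1.5 equiv)
Product: 9 (4S,5S)-4-[3,4-bis(triisopropylsilyloxy)phenyl]-5-[3,5-bis(triisopropylsilyloxy)phenyl]-2,2-dimethyl-1,3-dioxolane (trans)
Conditions: Ir[dF(CF3)ppy]2(dtbbpy)PF6 (2 mol %), NiCl2·glyme (10 mol %), dtbbpy (15 mol %), Cs2CO3, degassed DMF, 450 nm LEDs, 25 °C
Reagents that add atoms: none
Why: Second dual photoredox decarboxylative arylation, in which the C4 radical is arylated anti to the bulky C5 aryl group, giving the trans (4S,5S) diaryl dioxolane, i.e. the threo diol skeleton with its configuration relayed from L-tartrate.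

Step 7
Reactants: 9 (4S,5S)-4-[3,4-bis(triisopropylsilyloxy)phenyl]-5-[3,5-bis(triisopropylsilyloxy)phenyl]-2,2-dimethyl-1,3-dioxolane
Product: 10 (1S,2S)-1-[3,4-bis(triisopropylsilyloxy)phenyl]-2-[3,5-bis(triisopropylsilyloxy)phenyl]ethane-1,2-diol (threo)
Conditions: AcOH/H2O 4:1, 60 °C
Reagents that add atoms: none
Why: Acid-catalysed acetal hydrolysis with a weak acid that does not ionise the benzylic C–O bonds or cleave aryl silyl ethers, so both centres are retained.

Step 8
Reactants: 10 (1S,2S)-1-[3,4-bis(triisopropylsilyloxy)phenyl]-2-[3,5-bis(triisopropylsilyloxy)phenyl]ethane-1,2-diol; 11 4-fluoro-3-hydroxybenzaldehyde (1.2 equiv)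
Product: 15 (2S,3R)-3-[3,4-bis(triisopropylsilyloxy)phenyl]-2-[3,5-bis(triisopropylsilyloxy)phenyl]-2,3-dihydro-1,4-benzodioxine-6-carbaldehyde (cis), via cyclic sulfite 12 (not isolated), via potassium alkyl sulfite 13 (not isolated), via potassium alkoxide 14 (not isolated)
Conditions: SOCl2 (1.05 equiv), Et3N (2.5 equiv), THF, 0 °C; filter off Et3NHCl, exchange solvent for MeCN; then 11, K2CO3 (3 equiv), 75 °C
Reagents that add atoms: none
Why: Proposed new method: an invertive, SO2-extruding annulation of a 1,2-diol with an ortho-fluorophenol, in which the potassium phenoxide of 11 opens the in situ cyclic sulfite 12 by SN2 at the more electron-rich (para-silyloxy) benzylic carbon with inversion, the alkyl sulfite 13 loses SO2 to the alkoxide 14, and 14 closes the dioxane ring by intramolecular SNAr at the C–F carbon para to the formyl group with retention, so the threo diol gives the cis ring (catechol carbon S to R, resorcinol carbon stays S) with the meta oxygen on the catechol carbon; the closest known reactions are nucleophilic openings of cyclic sulfites and sulfates at benzylic carbon and tandem epoxide-opening/SNAr benzodioxane syntheses, and K2CO3/MeCN is chosen so that fluoride leaves solution as KF and spares the silyl ethers.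

Step 9
Reactants: 15 (2S,3R)-3-[3,4-bis(triisopropylsilyloxy)phenyl]-2-[3,5-bis(triisopropylsilyloxy)phenyl]-2,3-dihydro-1,4-benzodioxine-6-carbaldehyde
Product: 16 (2S,3R)-3-[3,4-bis(triisopropylsilyloxy)phenyl]-2-[3,5-bis(triisopropylsilyloxy)phenyl]-6-ethenyl-2,3-dihydro-1,4-benzodioxine
Conditions: MePPh3Br (1.5 equiv), KN(SiMe3)2 (1.4 equiv), THF, 0 °C to rt
Reagents that add atoms: methyltriphenylphosphonium bromide, C[P+](c1ccccc1)(c1ccccc1)c1ccccc1.[Br-]
Why: Wittig methylenation of an aryl aldehyde with a non-stabilised ylide; the two benzylic ether centres are not acidic and stay cis.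

Step 10
Reactants: 16 (2S,3R)-3-[3,4-bis(triisopropylsilyloxy)phenyl]-2-[3,5-bis(triisopropylsilyloxy)phenyl]-6-ethenyl-2,3-dihydro-1,4-benzodioxine; 4 1-bromo-3,5-bis(triisopropylsilyloxy)benzene (1.3 equiv)
Product: 17 (2S,3R)-3-[3,4-bis(triisopropylsilyloxy)phenyl]-2-[3,5-bis(triisopropylsilyloxy)phenyl]-6-[(E)-2-[3,5-bis(triisopropylsilyloxy)phenyl]ethenyl]-2,3-dihydro-1,4-benzodioxine
Conditions: Pd(OAc)2 (5 mol %), P(o-tol)3 (12 mol %), Et3N (3 equiv), DMF, 95 °C
Reagents that add atoms: none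
Why: Mizoroki–Heck arylation of the styrene, where syn insertion and syn β-hydride elimination give the (E)-stilbene and the ring stereocentres are not touched.

Step 11
Reactants: 17 (2S,3R)-3-[3,4-bis(triisopropylsilyloxy)phenyl]-2-[3,5-bis(triisopropylsilyloxy)phenyl]-6-[(E)-2-[3,5-bis(triisopropylsilyloxy)phenyl]ethenyl]-2,3-dihydro-1,4-benzodioxine
Product: 18 5-[(E)-2-[(2S,3R)-3-(3,4-dihydroxyphenyl)-2-(3,5-dihydroxyphenyl)-2,3-dihydro-1,4-benzodioxin-6-yl]ethenyl]benzene-1,3-diol (target)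
Conditions: Bu4NF (7 equiv), AcOH (7 equiv), THF, 0 °C to rt, argon
Reagents that add atoms: none
Why: Fluoride-mediated cleavage of the six aryl silyl ethers, buffered with acetic acid so that no phenoxide builds up that could open the cis-dioxane through a quinone methide and reclose it trans.

## Compound list

1 | 4-bromobenzene-1,2-diol | Oc1ccc(Br)cc1O | starting material
2 | 4-bromo-1,2-bis(triisopropylsilyloxy)benzene | CC(C)[Si](C(C)C)(C(C)C)Oc1ccc(Br)cc1O[Si](C(C)C)(C(C)C)C(C)C | intermediate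
3 | 5-bromobenzene-1,3-diol | Oc1cc(O)cc(Br)c1 | starting material
4 | 1-bromo-3,5-bis(triisopropylsilyloxy)benzene | CC(C)[Si](C(C)C)(C(C)C)Oc1cc(Br)cc(O[Si](C(C)C)(C(C)C)C(C)C)c1 | intermediate
5 | dimethyl (4R,5R)-2,2-dimethyl-1,3-dioxolane-4,5-dicarboxylate | COC(=O)[C@@H]1OC(C)(C)O[C@H]1C(=O)OC | starting material
6 | (4R,5R)-5-(methoxycarbonyl)-2,2-dimethyl-1,3-dioxolane-4-carboxylic acid | COC(=O)[C@@H]1OC(C)(C)O[C@H]1C(=O)O | intermediate
7 | methyl (4R,5S)-5-[3,4-bis(triisopropylsilyloxy)phenyl]-2,2-dimethyl-1,3-dioxolane-4-carboxylate | COC(=O)[C@@H]1OC(C)(C)O[C@H]1c2ccc(O[Si](C(C)C)(C(C)C)C(C)C)c(O[Si](C(C)C)(C(C)C)C(C)C)c2 | intermediate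
8 | (4R,5S)-5-[3,4-bis(triisopropylsilyloxy)phenyl]-2,2-dimethyl-1,3-dioxolane-4-carboxylic acid | OC(=O)[C@@H]1OC(C)(C)O[C@H]1c2ccc(O[Si](C(C)C)(C(C)C)C(C)C)c(O[Si](C(C)C)(C(C)C)C(C)C)c2 | intermediate
9 | (4S,5S)-4-[3,4-bis(triisopropylsilyloxy)phenyl]-5-[3,5-bis(triisopropylsilyloxy)phenyl]-2,2-dimethyl-1,3-dioxolane | CC(C)[Si](C(C)C)(C(C)C)Oc1cc(cc(O[Si](C(C)C)(C(C)C)C(C)C)c1)[C@@H]2OC(C)(C)O[C@H]2c3ccc(O[Si](C(C)C)(C(C)C)C(C)C)c(O[Si](C(C)C)(C(C)C)C(C)C)c3 | intermediate
10 | (1S,2S)-1-[3,4-bis(triisopropylsilyloxy)phenyl]-2-[3,5-bis(triisopropylsilyloxy)phenyl]ethane-1,2-diol | CC(C)[Si](C(C)C)(C(C)C)Oc1cc(cc(O[Si](C(C)C)(C(C)C)C(C)C)c1)[C@H](O)[C@@H](O)c2ccc(O[Si](C(C)C)(C(C)C)C(C)C)c(O[Si](C(C)C)(C(C)C)C(C)C)c2 | intermediate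
11 | 4-fluoro-3-hydroxybenzaldehyde | O=Cc1ccc(F)c(O)c1 | starting material
12 | (4S,5S)-4-[3,4-bis(triisopropylsilyloxy)phenyl]-5-[3,5-bis(triisopropylsilyloxy)phenyl]-1,3,2-dioxathiolane 2-oxide (either configuration at sulfur) | CC(C)[Si](C(C)C)(C(C)C)Oc1cc(cc(O[Si](C(C)C)(C(C)C)C(C)C)c1)[C@@H]2OS(=O)O[C@H]2c3ccc(O[Si](C(C)C)(C(C)C)C(C)C)c(O[Si](C(C)C)(C(C)C)C(C)C)c3 | intermediate (not isolated)
13 | potassium (1S,2R)-2-[3,4-bis(triisopropylsilyloxy)phenyl]-1-[3,5-bis(triisopropylsilyloxy)phenyl]-2-(2-fluoro-5-formylphenoxy)ethyl sulfite | O=Cc1ccc(F)c(c1)O[C@H](c2ccc(O[Si](C(C)C)(C(C)C)C(C)C)c(O[Si](C(C)C)(C(C)C)C(C)C)c2)[C@H](c3cc(O[Si](C(C)C)(C(C)C)C(C)C)cc(O[Si](C(C)C)(C(C)C)C(C)C)c3)OS(=O)[O-].[K+] | intermediate (not isolated)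
14 | potassium (1S,2R)-2-[3,4-bis(triisopropylsilyloxy)phenyl]-1-[3,5-bis(triisopropylsilyloxy)phenyl]-2-(2-fluoro-5-formylphenoxy)ethanolate | O=Cc1ccc(F)c(c1)O[C@H](c2ccc(O[Si](C(C)C)(C(C)C)C(C)C)c(O[Si](C(C)C)(C(C)C)C(C)C)c2)[C@H](c3cc(O[Si](C(C)C)(C(C)C)C(C)C)cc(O[Si](C(C)C)(C(C)C)C(C)C)c3)[O-].[K+] | intermediate (not isolated)
15 | (2S,3R)-3-[3,4-bis(triisopropylsilyloxy)phenyl]-2-[3,5-bis(triisopropylsilyloxy)phenyl]-2,3-dihydro-1,4-benzodioxine-6-carbaldehyde | O=Cc1ccc2c(c1)O[C@H](c3ccc(O[Si](C(C)C)(C(C)C)C(C)C)c(O[Si](C(C)C)(C(C)C)C(C)C)c3)[C@H](c4cc(O[Si](C(C)C)(C(C)C)C(C)C)cc(O[Si](C(C)C)(C(C)C)C(C)C)c4)O2 | intermediate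
16 | (2S,3R)-3-[3,4-bis(triisopropylsilyloxy)phenyl]-2-[3,5-bis(triisopropylsilyloxy)phenyl]-6-ethenyl-2,3-dihydro-1,4-benzodioxine | C=Cc1ccc2c(c1)O[C@H](c3ccc(O[Si](C(C)C)(C(C)C)C(C)C)c(O[Si](C(C)C)(C(C)C)C(C)C)c3)[C@H](c4cc(O[Si](C(C)C)(C(C)C)C(C)C)cc(O[Si](C(C)C)(C(C)C)C(C)C)c4)O2 | intermediate
17 | (2S,3R)-3-[3,4-bis(triisopropylsilyloxy)phenyl]-2-[3,5-bis(triisopropylsilyloxy)phenyl]-6-[(E)-2-[3,5-bis(triisopropylsilyloxy)phenyl]ethenyl]-2,3-dihydro-1,4-benzodioxine | CC(C)[Si](C(C)C)(C(C)C)Oc1cc(O[Si](C(C)C)(C(C)C)C(C)C)cc(/C=C/c2ccc3c(c2)O[C@H](c4ccc(O[Si](C(C)C)(C(C)C)C(C)C)c(O[Si](C(C)C)(C(C)C)C(C)C)c4)[C@H](c5cc(O[Si](C(C)C)(C(C)C)C(C)C)cc(O[Si](C(C)C)(C(C)C)C(C)C)c5)O3)c1 | intermediate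
18 | 5-[(E)-2-[(2S,3R)-3-(3,4-dihydroxyphenyl)-2-(3,5-dihydroxyphenyl)-2,3-dihydro-1,4-benzodioxin-6-yl]ethenyl]benzene-1,3-diol | Oc1cc(O)cc(/C=C/c2ccc3c(c2)O[C@H](c2ccc(O)c(O)c2)[C@H](c2cc(O)cc(O)c2)O3)c1 | target

## Step count and risks

Total step count: 11. Longest linear sequence: 9 steps (5 to 18, steps 3 to 11).

**Step 6, second decarboxylative arylation.** The acid is hindered, the bromide is moderately electron-rich, and the product carries two oxidisable arenes next to benzylic C–H bonds; low conversion or an eroded trans ratio are the likely failures. The fallback is a non-photochemical decarboxylative Negishi coupling and sets out from 8 and 4. Acid 8 is esterified with N-hydroxyphthalimide (DIC, catalytic DMAP, CH2Cl2) to the N-acyloxyphthalimide ester F1. Bromide 4 undergoes bromine–lithium exchange (n-BuLi, THF, −78 °C) to the aryllithium F2, which ZnCl2 converts into the arylzinc chloride F3. NiCl2·glyme with dtbbpy (20 mol % each) in THF/DMF at rt then couples F1 with F3 through the same dioxolanyl radical, again anti to the neighbouring aryl group. The fallback comes back to the route at 9.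

**Step 8, the proposed invertive sulfite annulation.** The risks are a slow opening of the cyclic sulfite, attack at the resorcinol-bearing carbon (which gives the regioisomeric cis ring), partial ionisation at the catechol-bearing carbon (which gives some trans isomer), and base-induced elimination to a deoxybenzoin. The fallback uses known chemistry and sets out from 10. Trimethyl orthoacetate with catalytic pyridinium p-toluenesulfonate in CH2Cl2 gives the cyclic orthoacetate F4. Me3SiCl opens it through the acetoxonium ion, with chloride entering at the catechol-bearing carbon with inversion, to give the chloro acetate F5. K2CO3 in MeOH at 0 °C removes the acetate and closes the trans epoxide F6 with a second inversion, so the diol configuration is retained overall. Heating F6 with 11 and K2CO3 in MeCN at 80 °C opens the epoxide at the catechol-bearing benzylic carbon with inversion, and the alkoxide 14 so formed closes by SNAr. The fallback comes back to the route at 15.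

**Step 11, sixfold desilylation.** The free para-hydroxyphenyl group next to a ring oxygen can open the cis-dioxane through a quinone methide under basic fluoride and reclose it trans, and the catechol is sensitive to air. The fallback never lets a phenoxide persist and sets out from 17. CsF with excess Ac2O in DMF at rt cleaves each silyl ether and acetylates the phenoxide at once, giving the stable, chromatographable hexaacetate F7. NH4OAc in MeOH/H2O at rt then removes the acetates under near-neutral conditions. The fallback comes back to the route at 18.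

## Further compounds

F1 | step 6 | 1,3-dioxoisoindolin-2-yl (4R,5S)-5-[3,4-bis(triisopropylsilyloxy)phenyl]-2,2-dimethyl-1,3-dioxolane-4-carboxylate | O=C(ON1C(=O)c2ccccc2C1=O)[C@@H]3OC(C)(C)O[C@H]3c4ccc(O[Si](C(C)C)(C(C)C)C(C)C)c(O[Si](C(C)C)(C(C)C)C(C)C)c4
F2 | step 6 | [3,5-bis(triisopropylsilyloxy)phenyl]lithium | [Li]c1cc(O[Si](C(C)C)(C(C)C)C(C)C)cc(O[Si](C(C)C)(C(C)C)C(C)C)c1
F3 | step 6 | [3,5-bis(triisopropylsilyloxy)phenyl]zinc chloride | Cl[Zn]c1cc(O[Si](C(C)C)(C(C)C)C(C)C)cc(O[Si](C(C)C)(C(C)C)C(C)C)c1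
F4 | step 8 | (4S,5S)-4-[3,4-bis(triisopropylsilyloxy)phenyl]-5-[3,5-bis(triisopropylsilyloxy)phenyl]-2-methoxy-2-methyl-1,3-dioxolane | CC(C)[Si](C(C)C)(C(C)C)Oc1cc(cc(O[Si](C(C)C)(C(C)C)C(C)C)c1)[C@@H]2OC(C)(OC)O[C@H]2c3ccc(O[Si](C(C)C)(C(C)C)C(C)C)c(O[Si](C(C)C)(C(C)C)C(C)C)c3
F5 | step 8 | (1S,2R)-2-[3,4-bis(triisopropylsilyloxy)phenyl]-1-[3,5-bis(triisopropylsilyloxy)phenyl]-2-chloroethyl acetate | Cl[C@H](c1ccc(O[Si](C(C)C)(C(C)C)C(C)C)c(O[Si](C(C)C)(C(C)C)C(C)C)c1)[C@H](c2cc(O[Si](C(C)C)(C(C)C)C(C)C)cc(O[Si](C(C)C)(C(C)C)C(C)C)c2)OC(C)=O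
F6 | step 8 | (2S,3S)-2-[3,4-bis(triisopropylsilyloxy)phenyl]-3-[3,5-bis(triisopropylsilyloxy)phenyl]oxirane | CC(C)[Si](C(C)C)(C(C)C)Oc1cc(cc(O[Si](C(C)C)(C(C)C)C(C)C)c1)[C@@H]2O[C@H]2c3ccc(O[Si](C(C)C)(C(C)C)C(C)C)c(O[Si](C(C)C)(C(C)C)C(C)C)c3
F7 | step 11 | 5-[(E)-2-[(2S,3R)-3-(3,4-diacetoxyphenyl)-2-(3,5-diacetoxyphenyl)-2,3-dihydro-1,4-benzodioxin-6-yl]ethenyl]-1,3-phenylene diacetate | CC(=O)Oc1cc(OC(C)=O)cc(/C=C/c2ccc3c(c2)O[C@H](c2ccc(OC(C)=O)c(OC(C)=O)c2)[C@H](c2cc(OC(C)=O)cc(OC(C)=O)c2)O3)c1
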